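The retrosynthesis cuts the aryl–vinyl bond of the stilbene, then the three C2–C3 bonds of the three trans-2,3-diaryl-2,3-dihydrobenzofurans in one operation. It then cuts the bond from the central carbene carbon to ring C and the two ArO–CH2 ether bonds, which lead back to one common bromo-hydroxybenzophenone hydrazone.
Enabling feature: in each five-membered ring C2 is an oxygen-bound benzylic CH bearing a para-oxygenated aryl group. C3 is a diarylmethine CH on the benzo-ring carbon ortho to that oxygen, so each C2–C3 bond maps onto a diaryl carbene ortho to an ArO–CH2–Ar ether. Ring A is the benzo ring of the left unit (Br, later styryl), ring B that of the central unit, ring C that of the right unit.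
Design constraint: the central and right carbene carbons are ortho neighbours on ring C. A 1,2-diaroylbenzene would give a phthalazine with hydrazine, and two adjacent diazo groups would reach the same ring by azine formation, so no diketone is made and the carbenes are released in turn in one flask.
Forward order: the common hydrazone is O-alkylated twice (right arm, left arm), both outer nitrogens are tosylated, and the arms are joined by aryllithium–nitrile addition. In step 12 the central ring closes first, then the left and right rings, then acid sets all three trans.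
Stereochemistry: the three C3 centres (all R) come from one enantiomer of a chiral dirhodium carboxylate acting on an achiral chain. The three C2 centres (all R) come from acid equilibration to the trans rings, and the E-alkene comes from the Heck reaction.
End game: the methyl ethers are exchanged for acetates before the alkene is introduced, so the last step is a mild, non-acidic aminolysis.

Key step: step 12

Assumption: Rh2(R-PTAD)4, dirhodium tetrakis[(R)-(1-adamantyl)(phthalimido)acetate], is written for the catalyst enantiomer that delivers 3R. If the sense of induction is the opposite on these substrates, Rh2(S-PTAD)4 is used and nothing else changes. C=N geometries are left undefined because both isomers give the same diazo compound.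

Step 1
Reactants: 1 1-bromo-3,5-dimethoxybenzene; 2 3,5-dimethoxybenzoyl chloride
Product: 3 (2-bromo-4,6-dimethoxyphenyl)(3,5-dimethoxyphenyl)methanone
Conditions: AlCl3 (1.2 equiv), CH2Cl2, 0 °C
Reagents that add atoms: none
Why: Friedel–Crafts acylation should go to the position para to one methoxy group and ortho to bromine rather than to the crowded site between the two methoxy groups, as is usual for 5-substituted resorcinol dimethyl ethers, so the carbonyl is placed between Br and OMe without any ortho-acylation of a phenol.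

Step 2
Reactants: 3 (2-bromo-4,6-dimethoxyphenyl)(3,5-dimethoxyphenyl)methanone
Product: 4 (2-bromo-6-hydroxy-4-methoxyphenyl)(3,5-dimethoxyphenyl)methanone
Conditions: BCl3 (1.5 equiv), CH2Cl2, −78 to 0 °C; H2O
Reagents that add atoms: none
Why: Chelation-directed aryl methyl ether cleavage, in which BCl3 bound to the ketone oxygen removes only the ortho methyl group through a six-membered chelate, is the standard route to 2-hydroxyaryl ketones.

Step 3
Reactants: 4 (2-bromo-6-hydroxy-4-methoxyphenyl)(3,5-dimethoxyphenyl)methanone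
Product: 5 hydrazone of 4, 3-bromo-2-[(3,5-dimethoxyphenyl)(hydrazinylidene)methyl]-5-methoxyphenol
Conditions: N2H4·H2O (20 equiv), AcOH (cat.), n-BuOH, 110 °C, N2
Reagents that add atoms: hydrazine, NN
Why: Hydrazone condensation is run at the least hindered stage (free phenol, small neighbours), 2,6-disubstituted benzophenones are known to condense near this temperature, and the O–H···N hydrogen bond together with the electron-rich ring should disfavour indazole closure onto C–Br.

Step 4
Reactants: 5 hydrazone of 4; 6 4-methoxybenzyl chloride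
Product: 7 [2-bromo-4-methoxy-6-(4-methoxybenzyloxy)phenyl](3,5-dimethoxyphenyl)methanone hydrazone
Conditions: K2CO3, Bu4NI (cat.), DMF, 23 °C
Reagents that add atoms: none
Why: Williamson ether synthesis should occur on oxygen because the phenoxide is far more nucleophilic than the conjugated hydrazone NH2, and it installs the ArO–CH2–Ar unit of the right ring.

Step 5
Reactants: 7 right-arm hydrazone
Product: 8 N-tosylhydrazone of [2-bromo-4-methoxy-6-(4-methoxybenzyloxy)phenyl](3,5-dimethoxyphenyl)methanone
Conditions: TsCl (1.1 equiv), pyridine, 0 to 23 °C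
Reagents that add atoms: 4-toluenesulfonyl chloride, Cc1ccc(cc1)S(=O)(=O)Cl
Why: N-sulfonylation of a preformed hydrazone reaches the hindered tosylhydrazone without a condensation at the crowded carbon and turns the nitrogen function into a poorly nucleophilic, base-triggered diazo source.

Step 6
Reactants: 9 2-fluoro-5-formylbenzonitrile; 10 4-methoxybenzyl alcohol
Product: 11 5-formyl-2-(4-methoxybenzyloxy)benzonitrile
Conditions: Cs2CO3, DMF, 60 °C
Reagents that add atoms: none
Why: Nucleophilic aromatic substitution by addition–elimination should be easy because fluoride is activated by the ortho nitrile and the para formyl group.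

Step 7
Reactants: 11 5-formyl-2-(4-methoxybenzyloxy)benzonitrile
Product: 12 5-(hydroxymethyl)-2-(4-methoxybenzyloxy)benzonitrile
Conditions: NaBH4, MeOH–THF, 0 °C
Reagents that add atoms: none
Why: Borohydride reduction is chemoselective for the aldehyde and leaves the nitrile and the benzyl aryl ether untouched.

Step 8
Reactants: 12 5-(hydroxymethyl)-2-(4-methoxybenzyloxy)benzonitrile
Product: 13 5-(bromomethyl)-2-(4-methoxybenzyloxy)benzonitrile
Conditions: CBr4, PPh3, CH2Cl2, 0 °C
Reagents that add atoms: carbon tetrabromide, BrC(Br)(Br)Br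
Why: The Appel reaction converts the benzylic alcohol into the bromide under neutral conditions that spare the acid-labile 4-methoxybenzyl aryl ether.

Step 9
Reactants: 5 hydrazone of 4; 13 5-(bromomethyl)-2-(4-methoxybenzyloxy)benzonitrile
Product: 14 5-({3-bromo-2-[(3,5-dimethoxyphenyl)(hydrazinylidene)methyl]-5-methoxyphenoxy}methyl)-2-(4-methoxybenzyloxy)benzonitrile
Conditions: K2CO3, DMF, 0 to 23 °C
Reagents that add atoms: none
Why: A second Williamson ether synthesis on the same phenoxide links ring A to ring B through the OCH2 group that becomes C2 of the left ring.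

Step 10
Reactants: 14 left-arm hydrazone nitrile
Product: 15 N-tosylhydrazone of 14
Conditions: TsCl (1.1 equiv), pyridine, 0 to 23 °C
Reagents that add atoms: 4-toluenesulfonyl chloride, Cc1ccc(cc1)S(=O)(=O)Cl
Why: N-sulfonylation of the hydrazone removes the free NH2 before the organolithium step and gives the second base-triggered diazo source.

Step 11
Reactants: 8 right-arm N-tosylhydrazone; 15 left-arm N-tosylhydrazone nitrile
Product: 19 achiral chain bearing a free central hydrazone plus two outer N-tosylhydrazones, via sodium tosylhydrazonate 16 (not isolated), via dilithio species 17 (not isolated), via N-H ketimine 18 (not isolated)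
Conditions: 15, NaH, THF, 0 °C; 8, n-BuLi (2.0 equiv), THF, −78 °C; combine, −78 to −20 °C; AcOH, N2H4 (1 M in THF, 10 equiv), EtOH, 23 °C
Reagents that add atoms: hydrazine, NN
Why: Bromine–lithium exchange on a pre-deprotonated N–H substrate, aryllithium addition to a sterically undemanding nitrile and transimination of the N–H ketimine with hydrazine are each standard, both tosylhydrazones are shielded as anions during the addition, exchange with the ring A bromide is slow at −78 °C, and the central C=N–NH2 group arises without the 1,2-diaroylbenzene that hydrazine would turn into a phthalazine.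

Step 12
Reactants: 19 achiral chain bearing a free central hydrazone plus two outer N-tosylhydrazones
Product: 25 all-trans octa-O-methyl bromo tris(dihydrobenzofuran) (2R,3R in each ring), via central diazo compound 20 (not isolated), via cis mono(dihydrobenzofuran) 21 (not isolated), via dilithium salt 22 (not isolated), via bis(diazo) compound 23 (not isolated), via all-cis tris(dihydrobenzofuran) 24 (not isolated)
Conditions: MnO2 (8 equiv), PhCF3, 0 °C; Rh2(R-PTAD)4 (1 mol%), 0 °C; LiOt-Bu (1 M in THF, 2.1 equiv), Rh2(R-PTAD)4 (1 mol%), 40 °C; Celite filtration; CF3CO2H, 0 to 23 °C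
Reagents that add atoms: none
Why: Proposed new method: MnO2 dehydrogenates only the free central hydrazone to 20, the dirhodium carboxylate expels N2 and the diaryl carbene abstracts a hydride-like hydrogen from the adjacent ArO–CH2–Ar group and collapses to the C2–C3 bond, and only afterwards does LiOt-Bu convert the two tosylhydrazones into salts that lose toluenesulfinate (Bamford–Stevens) and feed the same catalyst; the closest known reactions are the enantioselective donor/donor rhodium-carbene insertion into benzyl aryl ethers from MnO2-oxidised hydrazones and metal-catalysed cis-dihydrobenzofuran formation from tosylhydrazone salts, each shown for one ring at a time. Each of the three five-membered rings (central first, then left and right) closes by 1,5 C–H insertion, the carbene carbon (future C3) bonding to the OCH2 carbon (future C2) reached through C3a, C7a and O. The three C3 centres are set by the carbene face left open by the chiral carboxylate pocket, and because the reacting aryl group, the spectator aryl group and C2 are arranged alike at all three sites one catalyst enantiomer should give 3R each time. The three C2 centres form cis (2S) in the compact insertion transition state and are then inverted to 2R by CF3CO2H, which reversibly ionises the C2–O bond to a para-oxygen-stabilised benzylic cation and recloses it trans without touching C3. The step needs the flexible OCH2 group to win over attack by the ortho nitrogen function on ring C and over the tertiary C2–H of the ring already closed next door, which the staggered release should secure because the neighbour of the first carbene is a neutral, weakly nucleophilic tosylhydrazone, the neighbour of the later one is an sp3 C3–H centre, and the secondary, freely rotating, 4-methoxyphenyl-activated CH2 is the better hydride donor. Since three catalyst-controlled events act on an achiral chain, an event of the wrong sense gives a separable diastereomer, so the enantiomeric purity of 25 should exceed that of a single insertion.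

Step 13
Reactants: 25 all-trans octa-O-methyl bromo tris(dihydrobenzofuran)
Product: 27 octaacetate of the bromo tris(dihydrobenzofuran) (2R,3R in each ring), via octaphenol 26 (not isolated)
Conditions: BBr3 (24 equiv), CH2Cl2, −78 to 0 °C; H2O; Ac2O, pyridine, DMAP (cat.), 23 °C
Reagents that add atoms: acetic anhydride, CC(=O)OC(C)=O
Why: Lewis-acid cleavage of the aryl methyl ethers followed by peracetylation is done while no alkene is present, so acid-induced cyclisation of a styryl group onto the neighbouring resorcinol ring cannot occur, and any reversible opening at C2 returns to the trans ring already at equilibrium while C3 stays untouched.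

Step 14
Reactants: 27 octaacetate bromide; 28 4-acetoxystyrene
Product: 29 nonaacetate of the target (E-alkene; 2R,3R in each ring)
Conditions: Pd2(dba)3 (5 mol%), [HP(t-Bu)3]BF4 (12 mol%), Cy2NMe, 1,4-dioxane, 80 °C
Reagents that add atoms: none
Why: The Mizoroki–Heck reaction, with a bulky electron-rich phosphine for the ortho-substituted bromide, should give the E-stilbene through syn insertion and syn β-hydride elimination without affecting the six sp3 stereocentres.

Step 15
Reactants: 29 nonaacetate of the target
Product: 30 target CNP0184803.1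
Conditions: NH3 (7 M in MeOH), 0 to 23 °C, argon
Reagents that add atoms: none
Why: Aminolysis of the nine aryl acetates is mild and non-acidic, so the stilbene, the three dihydrobenzofuran rings and all stereocentres should remain unchanged.

Compound list
1 | 1-bromo-3,5-dimethoxybenzene | COc1cc(Br)cc(OC)c1 | starting material
2 | 3,5-dimethoxybenzoyl chloride | COc1cc(OC)cc(C(=O)Cl)c1 | starting material
3 | (2-bromo-4,6-dimethoxyphenyl)(3,5-dimethoxyphenyl)methanone | COc1cc(OC)cc(c1)C(=O)c1c(Br)cc(OC)cc1OC | intermediate
4 | (2-bromo-6-hydroxy-4-methoxyphenyl)(3,5-dimethoxyphenyl)methanone | COc1cc(OC)cc(c1)C(=O)c1c(Br)cc(OC)cc1O | intermediate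
5 | hydrazone of 4 | COc1cc(OC)cc(c1)C(=NN)c1c(Br)cc(OC)cc1O | intermediate
6 | 4-methoxybenzyl chloride | COc1ccc(CCl)cc1 | starting material
7 | right-arm hydrazone (O-4-methoxybenzyl ether of 5) | COc1ccc(COc2cc(OC)cc(Br)c2C(=NN)c2cc(OC)cc(OC)c2)cc1 | intermediate
8 | right-arm N-tosylhydrazone | COc1ccc(COc2cc(OC)cc(Br)c2C(=NNS(=O)(=O)c2ccc(C)cc2)c2cc(OC)cc(OC)c2)cc1 | intermediate
9 | 2-fluoro-5-formylbenzonitrile | N#Cc1cc(C=O)ccc1F | starting material
10 | 4-methoxybenzyl alcohol | COc1ccc(CO)cc1 | starting material
11 | 5-formyl-2-(4-methoxybenzyloxy)benzonitrile | COc1ccc(COc2ccc(C=O)cc2C#N)cc1 | intermediate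
12 | 5-(hydroxymethyl)-2-(4-methoxybenzyloxy)benzonitrile | COc1ccc(COc2ccc(CO)cc2C#N)cc1 | intermediate
13 | 5-(bromomethyl)-2-(4-methoxybenzyloxy)benzonitrile | COc1ccc(COc2ccc(CBr)cc2C#N)cc1 | intermediate
14 | left-arm hydrazone nitrile (ring A–OCH2–ring B) | COc1ccc(COc2ccc(COc3cc(OC)cc(Br)c3C(=NN)c3cc(OC)cc(OC)c3)cc2C#N)cc1 | intermediate
15 | left-arm N-tosylhydrazone nitrile | COc1ccc(COc2ccc(COc3cc(OC)cc(Br)c3C(=NNS(=O)(=O)c3ccc(C)cc3)c3cc(OC)cc(OC)c3)cc2C#N)cc1 | intermediate
16 | sodium salt of 15 | [Na+].COc1ccc(COc2ccc(COc3cc(OC)cc(Br)c3C(=N[N-]S(=O)(=O)c3ccc(C)cc3)c3cc(OC)cc(OC)c3)cc2C#N)cc1 | intermediate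
17 | N,C-dilithio derivative of 8 | [Li]c1cc(OC)cc(OCc2ccc(OC)cc2)c1C(=NN([Li])S(=O)(=O)c1ccc(C)cc1)c1cc(OC)cc(OC)c1 | intermediate
18 | central N–H ketimine with two outer N-tosylhydrazones | Brc1cc(OC)cc(OCc2ccc(OCc3ccc(OC)cc3)c(c2)C(=N)c2cc(OC)cc(OCc3ccc(OC)cc3)c2C(=NNS(=O)(=O)c2ccc(C)cc2)c2cc(OC)cc(OC)c2)c1C(=NNS(=O)(=O)c1ccc(C)cc1)c1cc(OC)cc(OC)c1 | intermediate
19 | key-step precursor: achiral tris(benzyl aryl ether), central free hydrazone, left and right N-tosylhydrazones | Brc1cc(OC)cc(OCc2ccc(OCc3ccc(OC)cc3)c(c2)C(=NN)c2cc(OC)cc(OCc3ccc(OC)cc3)c2C(=NNS(=O)(=O)c2ccc(C)cc2)c2cc(OC)cc(OC)c2)c1C(=NNS(=O)(=O)c1ccc(C)cc1)c1cc(OC)cc(OC)c1 | intermediate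
20 | central diaryldiazomethane | Brc1cc(OC)cc(OCc2ccc(OCc3ccc(OC)cc3)c(c2)C(=[N+]=[N-])c2cc(OC)cc(OCc3ccc(OC)cc3)c2C(=NNS(=O)(=O)c2ccc(C)cc2)c2cc(OC)cc(OC)c2)c1C(=NNS(=O)(=O)c1ccc(C)cc1)c1cc(OC)cc(OC)c1 | intermediate
21 | central ring closed, cis (2S,3R), both tosylhydrazones intact | Brc1cc(OC)cc(OCc2ccc3c(c2)[C@@H](c2cc(OC)cc(OCc4ccc(OC)cc4)c2C(=NNS(=O)(=O)c2ccc(C)cc2)c2cc(OC)cc(OC)c2)[C@@H](c2ccc(OC)cc2)O3)c1C(=NNS(=O)(=O)c1ccc(C)cc1)c1cc(OC)cc(OC)c1 | intermediate
22 | dilithium salt of 21 | [Li+].[Li+].Brc1cc(OC)cc(OCc2ccc3c(c2)[C@@H](c2cc(OC)cc(OCc4ccc(OC)cc4)c2C(=N[N-]S(=O)(=O)c2ccc(C)cc2)c2cc(OC)cc(OC)c2)[C@@H](c2ccc(OC)cc2)O3)c1C(=N[N-]S(=O)(=O)c1ccc(C)cc1)c1cc(OC)cc(OC)c1 | intermediate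
23 | left and right diazo groups (each released and consumed in turn, drawn together) | Brc1cc(OC)cc(OCc2ccc3c(c2)[C@@H](c2cc(OC)cc(OCc4ccc(OC)cc4)c2C(=[N+]=[N-])c2cc(OC)cc(OC)c2)[C@@H](c2ccc(OC)cc2)O3)c1C(=[N+]=[N-])c1cc(OC)cc(OC)c1 | intermediate
24 | all-cis tris(dihydrobenzofuran), (2S,3R) in each ring | Brc1cc(OC)cc2c1[C@@H](c1cc(OC)cc(OC)c1)[C@@H](c1ccc3c(c1)[C@@H](c1cc(OC)cc4c1[C@@H](c1cc(OC)cc(OC)c1)[C@@H](c1ccc(OC)cc1)O4)[C@@H](c1ccc(OC)cc1)O3)O2 | intermediate
25 | key-step product: all-trans octa-O-methyl bromo tris(dihydrobenzofuran), (2R,3R) in each ring | Brc1cc(OC)cc2c1[C@@H](c1cc(OC)cc(OC)c1)[C@H](c1ccc3c(c1)[C@@H](c1cc(OC)cc4c1[C@@H](c1cc(OC)cc(OC)c1)[C@H](c1ccc(OC)cc1)O4)[C@H](c1ccc(OC)cc1)O3)O2 | intermediate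
26 | octaphenol bromide | Brc1cc(O)cc2c1[C@@H](c1cc(O)cc(O)c1)[C@H](c1ccc3c(c1)[C@@H](c1cc(O)cc4c1[C@@H](c1cc(O)cc(O)c1)[C@H](c1ccc(O)cc1)O4)[C@H](c1ccc(O)cc1)O3)O2 | intermediate
27 | octaacetate bromide | Brc1cc(OC(C)=O)cc2c1[C@@H](c1cc(OC(C)=O)cc(OC(C)=O)c1)[C@H](c1ccc3c(c1)[C@@H](c1cc(OC(C)=O)cc4c1[C@@H](c1cc(OC(C)=O)cc(OC(C)=O)c1)[C@H](c1ccc(OC(C)=O)cc1)O4)[C@H](c1ccc(OC(C)=O)cc1)O3)O2 | intermediate
28 | 4-acetoxystyrene | C=Cc1ccc(OC(C)=O)cc1 | starting material
29 | nonaacetate of the target | CC(=O)Oc1ccc(/C=C/c2cc(OC(C)=O)cc3c2[C@@H](c2cc(OC(C)=O)cc(OC(C)=O)c2)[C@H](c2ccc4c(c2)[C@@H](c2cc(OC(C)=O)cc5c2[C@@H](c2cc(OC(C)=O)cc(OC(C)=O)c2)[C@H](c2ccc(OC(C)=O)cc2)O5)[C@H](c2ccc(OC(C)=O)cc2)O4)O3)cc1 | intermediate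
30 | CNP0184803.1 | Oc1ccc(/C=C/c2cc(O)cc3c2[C@@H](c2cc(O)cc(O)c2)[C@H](c2ccc4c(c2)[C@@H](c2cc(O)cc5c2[C@@H](c2cc(O)cc(O)c2)[C@H](c2ccc(O)cc2)O5)[C@H](c2ccc(O)cc2)O4)O3)cc1 | target

Total step count: 15. Longest linear sequence: 10 (steps 1, 2, 3, 9, 10, 11, 12, 13, 14, 15).

Steps most likely to fail

Step 12. Four processes may go wrong:
- the first carbene is captured by a nitrogen of the neighbouring tosylhydrazone;
- the two di-ortho-substituted diazo groups lose nitrogen slowly at the crowded catalyst;
- facial selectivity erodes at 40 °C;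
- the opened C2 cation undergoes Friedel–Crafts capture during the acid equilibration.

The fallback sets out from 7 and 14 and closes the rings one at a time by the established single-insertion protocol. Hydrazone 7 is oxidised with MnO2 to the diazo compound F1, which Rh2(R-PTAD)4 cyclises to the cis right-hand bromodihydrobenzofuran F2. Hydrazone 14 is oxidised in the same way to the diazo compound F3 and cyclised to the cis left-hand dihydrobenzofuran nitrile F4. Neither is treated with acid at this stage, because the remaining 4-methoxybenzyl aryl ether of F4 is acid-labile. Bromine–lithium exchange on F2 gives the aryllithium F5. This adds to the nitrile of F4 to give the ketimine F6, and hydrazine exchange gives the hydrazone F7, whose neighbour on ring C is now an sp3 carbon, so no phthalazine can form. MnO2 oxidation to the diazo compound F8 and a third single insertion bring the fallback back to the route at 24, which is equilibrated with acid to 25 as before.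

Step 11. Four processes may go wrong:
- the hindered aryllithium is quenched by protons or scrambles halogen with the ring A bromide;
- addition to the nitrile is sluggish;
- exchange at the hindered ketimine is slow;
- the new NH2 group closes onto the neighbouring tosylhydrazone carbon with loss of tosylhydrazide.

The fallback sets out from 15 and never exposes a free NH2 group next to ring C. DIBAL-H reduction of the nitrile and hydrolysis give the aldehyde F9. After deprotonation with NaH, F9 is attacked by 17 to give the carbinol F10, and MnO2 oxidises this to the ketone F11. Condensation with 1,2-bis(tert-butyldimethylsilyl)hydrazine under Sc(OTf)3 catalysis gives the N-silylhydrazone F12, whose bulky silylated nitrogen should not cyclise. In the flask of step 12, (difluoroiodo)benzene with 2-chloropyridine replaces MnO2 and converts F12 into the diazo compound, so the fallback comes back to the route at 20.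

Step 13. Three processes may go wrong: cleavage stops before all eight methyl ethers are removed, the C2–O bonds open irreversibly under the Lewis acid, or the resulting cations alkylate the electron-rich rings. The fallback sets out from 25 and avoids cation-forming conditions. A Heck coupling with commercial 4-methoxystyrene (same catalyst system as step 14) gives the nona-O-methyl ether F13. The coupling comes first so that no aryl bromide is exposed to thiolate. All nine methyl groups are then removed by SN2 attack of sodium ethanethiolate in DMF at 130 °C under argon, followed by mild acidification, and the fallback comes back to the route at 30.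

Further compounds
F1 | step 12 | diazo compound from 7 | COc1ccc(COc2cc(OC)cc(Br)c2C(=[N+]=[N-])c2cc(OC)cc(OC)c2)cc1
F2 | step 12 | (2S,3R)-cis-4-bromo-3-(3,5-dimethoxyphenyl)-6-methoxy-2-(4-methoxyphenyl)-2,3-dihydrobenzofuran | Brc1cc(OC)cc2c1[C@@H](c1cc(OC)cc(OC)c1)[C@@H](c1ccc(OC)cc1)O2
F3 | step 12 | diazo compound from 14 | COc1ccc(COc2ccc(COc3cc(OC)cc(Br)c3C(=[N+]=[N-])c3cc(OC)cc(OC)c3)cc2C#N)cc1
F4 | step 12 | (2S,3R)-cis left dihydrobenzofuran carrying 3-cyano-4-(4-methoxybenzyloxy)phenyl at C2 | Brc1cc(OC)cc2c1[C@@H](c1cc(OC)cc(OC)c1)[C@@H](c1ccc(OCc3ccc(OC)cc3)c(C#N)c1)O2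
F5 | step 12 | aryllithium from F2 | [Li]c1cc(OC)cc2c1[C@@H](c1cc(OC)cc(OC)c1)[C@@H](c1ccc(OC)cc1)O2
F6 | step 12 | central N–H ketimine between the closed cis left and right units | Brc1cc(OC)cc2c1[C@@H](c1cc(OC)cc(OC)c1)[C@@H](c1ccc(OCc3ccc(OC)cc3)c(c1)C(=N)c1cc(OC)cc3c1[C@@H](c1cc(OC)cc(OC)c1)[C@@H](c1ccc(OC)cc1)O3)O2
F7 | step 12 | central hydrazone between the closed cis left and right units | Brc1cc(OC)cc2c1[C@@H](c1cc(OC)cc(OC)c1)[C@@H](c1ccc(OCc3ccc(OC)cc3)c(c1)C(=NN)c1cc(OC)cc3c1[C@@H](c1cc(OC)cc(OC)c1)[C@@H](c1ccc(OC)cc1)O3)O2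
F8 | step 12 | central diazo compound between the closed cis left and right units | Brc1cc(OC)cc2c1[C@@H](c1cc(OC)cc(OC)c1)[C@@H](c1ccc(OCc3ccc(OC)cc3)c(c1)C(=[N+]=[N-])c1cc(OC)cc3c1[C@@H](c1cc(OC)cc(OC)c1)[C@@H](c1ccc(OC)cc1)O3)O2
F9 | step 11 | aldehyde from 15 | COc1ccc(COc2ccc(COc3cc(OC)cc(Br)c3C(=NNS(=O)(=O)c3ccc(C)cc3)c3cc(OC)cc(OC)c3)cc2C=O)cc1
F10 | step 11 | central carbinol (racemic) with two outer N-tosylhydrazones | Brc1cc(OC)cc(OCc2ccc(OCc3ccc(OC)cc3)c(c2)C(O)c2cc(OC)cc(OCc3ccc(OC)cc3)c2C(=NNS(=O)(=O)c2ccc(C)cc2)c2cc(OC)cc(OC)c2)c1C(=NNS(=O)(=O)c1ccc(C)cc1)c1cc(OC)cc(OC)c1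
F11 | step 11 | central ketone with two outer N-tosylhydrazones | Brc1cc(OC)cc(OCc2ccc(OCc3ccc(OC)cc3)c(c2)C(=O)c2cc(OC)cc(OCc3ccc(OC)cc3)c2C(=NNS(=O)(=O)c2ccc(C)cc2)c2cc(OC)cc(OC)c2)c1C(=NNS(=O)(=O)c1ccc(C)cc1)c1cc(OC)cc(OC)c1
F12 | step 11 | central N-(tert-butyldimethylsilyl)hydrazone with two outer N-tosylhydrazones | Brc1cc(OC)cc(OCc2ccc(OCc3ccc(OC)cc3)c(c2)C(=NN[Si](C)(C)C(C)(C)C)c2cc(OC)cc(OCc3ccc(OC)cc3)c2C(=NNS(=O)(=O)c2ccc(C)cc2)c2cc(OC)cc(OC)c2)c1C(=NNS(=O)(=O)c1ccc(C)cc1)c1cc(OC)cc(OC)c1
F13 | step 13 | nona-O-methyl ether of the target | COc1ccc(/C=C/c2cc(OC)cc3c2[C@@H](c2cc(OC)cc(OC)c2)[C@H](c2ccc4c(c2)[C@@H](c2cc(OC)cc5c2[C@@H](c2cc(OC)cc(OC)c2)[C@H](c2ccc(OC)cc2)O5)[C@H](c2ccc(OC)cc2)O4)O3)cc1
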